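If solid D stands in a flask and holds c_X at one level whatever the charge, then Q forms at one molar rate (a pseudo-zero-order feed), and I can carry that rate from the larch run to the new flask.

| flask | D | remark | time |
|---|---|---|---|
| larch | 0.65 M | run made earlier |  |
| flask | 0.43 M |  | 2.5 min |

larch run (percent of the D charged)

| time / s | Q / % | L / % |
|---|---|---|
| 10.0 | 2.3 | 2.1 |
| 12.0 | 1.5 | 2.1 |
| 20.0 | 3.2 | 3.2 |
| 25.0 | 4.0 | 4.7 |
| 30.0 | 5.7 | 6.5 |

(standard deviation of a reading: 0.5 percentage points)

- in percentages every species weighs as the D in it: one J counts as two
- as a solid, counted per litre of solution: D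
- the numbers in the tables scatter by 0.5 percentage points (one standard deviation)
- steps under discussion: X <-> L; X <-> Q; X <-> E; 2 X -> J; D <-> X
- at the start none of D is in solution

- the moment within 2.5 min at which there is most Q
- the amount of Q, in percent of the D charged, at that time

I replace the curve of Q in the larch run by its mean. The last reading, 5.7 % of 0.65 M at 30.0 s, gives the mean feed of Q, the molar amount of Q formed per litre and second from the start to that reading, of 0.00123 M s⁻¹. This line stands 0.78 percentage points above the reading at 12.0 s, where the scatter is 0.5 points.

I now build the new flask up. Taking this step by itself, I carry Q along the line to 43.1 % of the smaller charge at 2.5 min. Adding L at its own mean feed, 0.00141 M s⁻¹, does not cut the line in this reckoning, since the two together take 2.71 min to use up the charge, later than 2.5 min. But E and J are not read, and what they take comes out of the same charge. If they drain as much as Q and L together, a guess with no reading behind it, the reckoned life of the charge is 1.36 min. I commit to a peak near that time, with Q at 23.4 %.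

The forecast gives 2.5 min (1.6 min to 2.5 min) and 30 % (16 % to 45 %), later and higher than my reckoning, with the words “Nothing yet shows Q falling”.

The new flask gives 17.6 % at 1.32 min.

    X ⇌ L (K = 1.70, k = 0.0270 s⁻¹)
    X ⇌ Q (K = 1.90, k = 0.0230 s⁻¹)
    X ⇌ E (K = 0.330, k = 0.100 s⁻¹)
    2 X → J (k = 0.310 M⁻¹ s⁻¹)
    D ⇌ X, rate k5*(cs5 - [X]) while solid is left; crystals form when [X] > cs5 (solubility = 0.280 M, k = 0.0370 s⁻¹)

At that peak of the new flask D stands at 0 %, and the line carried to the same time gives 22.8 %, which is 5.3 points above the flask. The neighbouring flask is the same one read at 40 s, when D still stands at 25.5 %. There the same feed over the same charge gives 11.5 %, and that flask holds Q at 11.2 %.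

(The runs come from a simulation for an exercise; scatter was added.)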